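**Retrosynthetic overview**
1. Target 22 ← methacrylation of the free hydroxyl of tricyclic hydroxy angelate 20.
2. 20 ← transannular crossed [2+2] photocycloaddition of the 11-membered trienone 19 (bonds C10–C4 and C11–C5); the cyclobutane, cyclohexenone and cycloheptane rings form in this one step.
3. 19 ← intramolecular Heck closure of iodo dienone 18 ← anti-diol 15 ← boron aldol of methyl ketone 12 with enal 8.
4. 8 ← olefination, ynone formation and hydroiodination from 1, 2 and 5; 12 ← prenyl Grignard reagent and acetic anhydride.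
5. Ring order: 11-membered carbocycle first, then the four-, six- and seven-membered rings together.

Assumption: aldol 14 is formed in about 85–90 % ee and is brought to a single enantiomer by one recrystallisation of diol 15.

**Step 1**
Reactants: 1 1,1-dimethoxypropan-2-one; 2 diethyl {2-[methoxy(methyl)amino]-2-oxoethyl}phosphonate
Product: 4 (2E)-N,4,4-trimethoxy-N,3-dimethylbut-2-enamide, via sodium phosphonate anion 3 (not isolated)
Conditions: NaH, THF, 0 °C; then 1, 0 → 40 °C
Reagents that add atoms: none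
Why: Horner–Wadsworth–Emmons olefination of the activated α,α-dialkoxy ketone places the acetal carbon trans to the carbonyl (E), and the minor Z isomer is removed by chromatography.

**Step 2**
Reactants: 4 (2E)-N,4,4-trimethoxy-N,3-dimethylbut-2-enamide; 5 prop-1-yn-1-ylmagnesium bromide
Product: 6 (2E)-1,1-dimethoxy-2-methylhept-2-en-5-yn-4-one
Conditions: THF, −20 → 0 °C; sat. aq. NH4Cl
Reagents that add atoms: none
Why: Weinreb ketone synthesis, in which the chelated tetrahedral adduct of the alkynyl Grignard reagent collapses only on work-up, so one 1,2-addition gives the ynone.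

**Step 3**
Reactants: 6 (2E)-1,1-dimethoxy-2-methylhept-2-en-5-yn-4-one
Product: 8 (2E,5Z)-6-iodo-2-methyl-4-oxohepta-2,5-dienal, via iodo acetal 7 (not isolated)
Conditions: NaI, AcOH, 23 °C; then H2O, 23 °C (dark)
Reagents that add atoms: sodium iodide, [Na+].[I-]; water, O
Why: Conjugate hydroiodination of the ynone (anti addition, kinetic Z isomer with iodine cis to the carbonyl) is followed by hydrolysis of the labile enal acetal in the same aqueous acid.

**Step 4**
Reactants: 9 1-chloro-3-methylbut-2-ene; 10 acetic anhydride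
Product: 12 3,3-dimethylpent-4-en-2-one, via prenylmagnesium chloride 11 (not isolated)
Conditions: Mg, THF, 0 °C; then added to 10, THF, −78 °C
Reagents that add atoms: none
Why: Grignard acylation with allylic transposition (SE2′) gives the α,α-dimethyl allyl ketone, and the hindered product resists a second addition at −78 °C.

**Step 5**
Reactants: 12 3,3-dimethylpent-4-en-2-one; 8 (2E,5Z)-6-iodo-2-methyl-4-oxohepta-2,5-dienal
Product: 14 (6R,7E,10Z)-6-hydroxy-11-iodo-3,3,7-trimethyldodeca-1,7,10-triene-4,9-dione, via diisopinocampheylboron enolate 13 (not isolated)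
Conditions: (−)-Ipc2BCl, Et3N, Et2O, 0 °C; then 8, −78 → −20 °C; H2O2, MeOH, pH 7 buffer, 0 °C
Reagents that add atoms: none
Why: Paterson boron aldol reaction, in which the methyl-ketone enol borinate from (−)-Ipc2BCl attacks the re face of the aldehyde through a cyclic transition state and sets the (R)-carbinol, the aldehyde reacting in preference to the dienone carbonyl.

**Step 6**
Reactants: 14 (6R,7E,10Z)-6-hydroxy-11-iodo-3,3,7-trimethyldodeca-1,7,10-triene-4,9-dione
Product: 15 (2Z,5E,7R,9R)-7,9-dihydroxy-2-iodo-6,10,10-trimethyldodeca-2,5,11-trien-4-one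
Conditions: Me4NBH(OAc)3, MeCN/AcOH (1:1), −30 → −20 °C
Reagents that add atoms: none
Why: Evans–Saksena reduction, in which the existing hydroxyl binds the triacetoxyborohydride and delivers hydride intramolecularly through a chair transition state, giving the 1,3-anti diol (new C9 centre R) and leaving the non-hydroxylated dienone untouched.

**Step 7**
Reactants: 15 (2Z,5E,7R,9R)-7,9-dihydroxy-2-iodo-6,10,10-trimethyldodeca-2,5,11-trien-4-one; 16 angelic acid [(2Z)-2-methylbut-2-enoic acid]
Product: 18 (2Z,5E,7R,9R)-9-hydroxy-2-iodo-6,10,10-trimethyl-4-oxododeca-2,5,11-trien-7-yl (2Z)-2-methylbut-2-enoate, via mixed anhydride 17 (not isolated)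
Conditions: 16, 2,4,6-Cl3C6H2COCl, Et3N, toluene, 23 °C; then 15, 70 °C
Reagents that add atoms: none
Why: Yamaguchi-type esterification with the preformed mixed anhydride acylates the allylic C7 hydroxyl selectively because the C9 hydroxyl is neopentylic, and the DMAP-free conditions keep the angelate Z.

**Step 8**
Reactants: 18 (2Z,5E,7R,9R)-9-hydroxy-2-iodo-6,10,10-trimethyl-4-oxododeca-2,5,11-trien-7-yl (2Z)-2-methylbut-2-enoate
Product: 19 (2Z,4E,7R,9R,10E)-7-hydroxy-3,6,6,10-tetramethyl-9-[(2Z)-2-methylbut-2-enoyloxy]cycloundeca-2,4,10-trien-1-one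
Conditions: Pd(OAc)2 (20 mol %), tri(2-furyl)phosphine (40 mol %), Ag2CO3, MeCN, 2 mM (slow addition), 70 °C
Reagents that add atoms: none
Why: Intramolecular Heck reaction (endo macrocyclisation), in which zerovalent palladium inserts into the β-iodoenone C–I bond with retention, the vinyl-palladium adds to the unhindered terminal carbon of the vinyl group, and β-hydride elimination (possible only toward C4 because C6 is quaternary) gives the 4E diene.

**Step 9**
Reactants: 19 (2Z,4E,7R,9R,10E)-7-hydroxy-3,6,6,10-tetramethyl-9-[(2Z)-2-methylbut-2-enoyloxy]cycloundeca-2,4,10-trien-1-one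
Product: 20 (1R,2S,4R,6R,7R,8R)-4-hydroxy-3,3,7,11-tetramethyl-9-oxotricyclo[5.4.0.0^{2,8}]undec-10-en-6-yl (2Z)-2-methylbut-2-enoate
Conditions: thioxanthen-9-one (10 mol %), 405 nm LEDs, degassed CH2Cl2, 5 mM, 0 °C
Reagents that add atoms: none
Why: Proposed new method: triplet sensitisation of the 2,4-dienone puts spin density on C5, which adds to C11 to give the biradical stabilised at both ends (oxapentadienyl over C4/C2/O and tertiary C10) and then closes C10–C4, the four-carbon C6–C9 bridge allowing only the syn-methyl/anti-bridge arrangement at the four new stereocentres and the C9 angelate lying anti to the forming C10–C4 bond so that the (7R,9R) diol unit fixes the absolute sense; the closest known reaction types are the transannular crossed [2+2] photocycloaddition of humulane-type macrocyclic enones and the visible-light energy-transfer crossed [2+2] of dienones to bicyclo[3.1.1]heptanones.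

**Step 10**
Reactants: 20 (1R,2S,4R,6R,7R,8R)-4-hydroxy-3,3,7,11-tetramethyl-9-oxotricyclo[5.4.0.0^{2,8}]undec-10-en-6-yl (2Z)-2-methylbut-2-enoate; 21 2-methylprop-2-enoyl chloride
Product: 22 (1R,2S,4R,6R,7R,8R)-3,3,7,11-tetramethyl-4-[(2-methylprop-2-enoyl)oxy]-9-oxotricyclo[5.4.0.0^{2,8}]undec-10-en-6-yl (2Z)-2-methylbut-2-enoate
Conditions: 21, Et3N, DMAP (cat.), BHT (trace), CH2Cl2, 0 → 23 °C
Reagents that add atoms: none
Why: DMAP-catalysed acylation of the remaining neopentylic secondary alcohol touches no stereocentre, and BHT suppresses radical polymerisation of the methacrylate.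

**Compound list**
1 | 1,1-dimethoxypropan-2-one | CC(=O)C(OC)OC | starting material
2 | diethyl {2-[methoxy(methyl)amino]-2-oxoethyl}phosphonate | CCOP(=O)(CC(=O)N(C)OC)OCC | starting material
3 | sodium salt of the carbanion of 2 | CCOP(=O)([CH-]C(=O)N(C)OC)OCC.[Na+] | intermediate
4 | (2E)-N,4,4-trimethoxy-N,3-dimethylbut-2-enamide | CON(C)C(=O)/C=C(C)/C(OC)OC | intermediate
5 | prop-1-yn-1-ylmagnesium bromide | CC#C[Mg]Br | starting material
6 | (2E)-1,1-dimethoxy-2-methylhept-2-en-5-yn-4-one | CC#CC(=O)/C=C(C)/C(OC)OC | intermediate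
7 | (2E,5Z)-6-iodo-1,1-dimethoxy-2-methylhepta-2,5-dien-4-one | COC(OC)/C(C)=C/C(=O)/C=C(\I)C | intermediate
8 | (2E,5Z)-6-iodo-2-methyl-4-oxohepta-2,5-dienal | O=C/C(C)=C/C(=O)/C=C(\I)C | intermediate
9 | 1-chloro-3-methylbut-2-ene | CC(C)=CCCl | starting material
10 | acetic anhydride | CC(=O)OC(C)=O | starting material
11 | (3-methylbut-2-en-1-yl)magnesium chloride | CC(C)=CC[Mg]Cl | intermediate
12 | 3,3-dimethylpent-4-en-2-one | CC(=O)C(C)(C)C=C | intermediate
13 | 3,3-dimethylpenta-1,4-dien-2-yl diisopinocampheylborinate (isopinocampheyl groups from (+)-α-pinene) | C=CC(C)(C)C(=C)OB([C@@H]1C[C@@H]2C[C@H]([C@H]1C)C2(C)C)[C@@H]1C[C@@H]2C[C@H]([C@H]1C)C2(C)C | intermediate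
14 | (6R,7E,10Z)-6-hydroxy-11-iodo-3,3,7-trimethyldodeca-1,7,10-triene-4,9-dione | C=CC(C)(C)C(=O)C[C@@H](O)/C(C)=C/C(=O)/C=C(\I)C | intermediate
15 | (2Z,5E,7R,9R)-7,9-dihydroxy-2-iodo-6,10,10-trimethyldodeca-2,5,11-trien-4-one | C=CC(C)(C)[C@H](O)C[C@@H](O)/C(C)=C/C(=O)/C=C(\I)C | intermediate
16 | angelic acid, (2Z)-2-methylbut-2-enoic acid | OC(=O)/C(C)=C\C | starting material
17 | (2Z)-2-methylbut-2-enoic 2,4,6-trichlorobenzoic anhydride | O=C(OC(=O)/C(C)=C\C)c1c(Cl)cc(Cl)cc1Cl | intermediate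
18 | (2Z,5E,7R,9R)-9-hydroxy-2-iodo-6,10,10-trimethyl-4-oxododeca-2,5,11-trien-7-yl (2Z)-2-methylbut-2-enoate | C=CC(C)(C)[C@H](O)C[C@@H](OC(=O)/C(C)=C\C)/C(C)=C/C(=O)/C=C(\I)C | intermediate
19 | (2Z,4E,7R,9R,10E)-7-hydroxy-3,6,6,10-tetramethyl-9-[(2Z)-2-methylbut-2-enoyloxy]cycloundeca-2,4,10-trien-1-one | O=C1/C=C(C)\C=C\C(C)(C)[C@H](O)C[C@@H](OC(=O)/C(C)=C\C)/C(C)=C/1 | intermediate
20 | (1R,2S,4R,6R,7R,8R)-4-hydroxy-3,3,7,11-tetramethyl-9-oxotricyclo[5.4.0.0^{2,8}]undec-10-en-6-yl (2Z)-2-methylbut-2-enoate | O[C@@H]1C[C@@H](OC(=O)/C(C)=C\C)[C@@]2(C)[C@@H]3C(=O)C=C(C)[C@H]2[C@@H]3C1(C)C | intermediate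
21 | 2-methylprop-2-enoyl chloride | C=C(C)C(Cl)=O | starting material
22 | (1R,2S,4R,6R,7R,8R)-3,3,7,11-tetramethyl-4-[(2-methylprop-2-enoyl)oxy]-9-oxotricyclo[5.4.0.0^{2,8}]undec-10-en-6-yl (2Z)-2-methylbut-2-enoate | C=C(C)C(=O)O[C@@H]1C[C@@H](OC(=O)/C(C)=C\C)[C@@]2(C)[C@@H]3C(=O)C=C(C)[C@H]2[C@@H]3C1(C)C | target

**Totals**
Total step count: 10. Longest linear sequence: 9 steps (steps 1, 2, 3, 5, 6, 7, 8, 9, 10). Step 4 is the only side branch.

**Steps most likely to fail, with fallbacks**

Step 9 (key photocycloaddition). The macrocycle could instead close in the straight mode (C11–C4 and C10–C5, a 5-4-6 skeleton), or the facial control by the C9 ester could be weak. The sensitiser could also slowly isomerise the angelate to the tiglate. The fallback sets out from 15 and returns at 22. It turns the C10=C11 alkene into an ene-dione, so that attack of C5 on C11 becomes a Michael-type radical addition that leaves a tertiary α-keto radical at C10. MnO2 in CH2Cl2 oxidises only the allylic hydroxyl of 15 and gives (2Z,5E,9R)-9-hydroxy-2-iodo-6,10,10-trimethyldodeca-2,5,11-triene-4,7-dione F4. Heck closure under the step 8 conditions gives (2Z,4E,7R,10E)-7-hydroxy-3,6,6,10-tetramethylcycloundeca-2,4,10-triene-1,9-dione F5. Sensitised irradiation as in step 9 gives (1R,2S,4R,7R,8R)-4-hydroxy-3,3,7,11-tetramethyltricyclo[5.4.0.0^{2,8}]undec-10-ene-6,9-dione F6; here only the C7 stereocentre of F5 directs the facial sense, so a diastereomer separation may be needed. Acylation with 21 gives (1R,2S,4R,7R,8R)-3,3,7,11-tetramethyl-6,9-dioxotricyclo[5.4.0.0^{2,8}]undec-10-en-4-yl 2-methylprop-2-enoate F7. Reagent-controlled reduction of the saturated ketone with (S)-2-methyl-CBS-oxazaborolidine and catecholborane at −78 °C gives (1R,2S,4R,6R,7R,8R)-6-hydroxy-3,3,7,11-tetramethyl-9-oxotricyclo[5.4.0.0^{2,8}]undec-10-en-4-yl 2-methylprop-2-enoate F8; competing reduction of the enone is the weak point. Esterification with mixed anhydride 17 then gives 22.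

Step 8 (11-membered Heck closure). Oligomerisation or failure of the medium-ring closure is the main danger. The fallback sets out from 8 and 12 and returns at 19. It makes the diene bond intermolecularly and closes the ring at the aldol bond instead. Heck coupling of 8 with 12 (Pd(OAc)2, Ag2CO3, MeCN, 50 °C) gives the open-chain keto aldehyde (2E,5Z,7E)-2,6,9,9-tetramethyl-4,10-dioxoundeca-2,5,7-trienal F1. Slow addition of F1 to (−)-Ipc2BCl and Et3N at high dilution enolises only the methyl ketone and gives the macrocyclic aldol (2Z,4E,9R,10E)-9-hydroxy-3,6,6,10-tetramethylcycloundeca-2,4,10-triene-1,7-dione F2. Reduction with Me4NBH(OAc)3 gives (2Z,4E,7R,9R,10E)-7,9-dihydroxy-3,6,6,10-tetramethylcycloundeca-2,4,10-trien-1-one F3. Acylation of the allylic hydroxyl with 17 gives 19.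

Step 7 (selective mono-angeloylation). Diacylation, acylation at the wrong hydroxyl or 1,3-acyl migration would lose the differentiation of the two oxygens. The fallback sets out from 14 and returns at 18. It installs the ester while only one hydroxyl exists. Esterification of 14 with 17 (toluene, 40 °C) gives (6R,7E,10Z)-11-iodo-3,3,7-trimethyl-4,9-dioxododeca-1,7,10-trien-6-yl (2Z)-2-methylbut-2-enoate F9. Reagent-controlled reduction of its saturated ketone (tert-alkyl against CH2) with (S)-2-methyl-CBS-oxazaborolidine and catecholborane at −78 °C gives 18; β-elimination of the ester and competing reduction of the dienone are the risks there.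

**Further compounds**
F1 | step 8 | (2E,5Z,7E)-2,6,9,9-tetramethyl-4,10-dioxoundeca-2,5,7-trienal | CC(=O)C(C)(C)/C=C/C(C)=C\C(=O)/C=C(C)/C=O
F2 | step 8 | (2Z,4E,9R,10E)-9-hydroxy-3,6,6,10-tetramethylcycloundeca-2,4,10-triene-1,7-dione | O=C1/C=C(C)\C=C\C(C)(C)C(=O)C[C@@H](O)/C(C)=C/1
F3 | step 8 | (2Z,4E,7R,9R,10E)-7,9-dihydroxy-3,6,6,10-tetramethylcycloundeca-2,4,10-trien-1-one | O=C1/C=C(C)\C=C\C(C)(C)[C@H](O)C[C@@H](O)/C(C)=C/1
F4 | step 9 | (2Z,5E,9R)-9-hydroxy-2-iodo-6,10,10-trimethyldodeca-2,5,11-triene-4,7-dione | C=CC(C)(C)[C@H](O)CC(=O)/C(C)=C/C(=O)/C=C(\I)C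
F5 | step 9 | (2Z,4E,7R,10E)-7-hydroxy-3,6,6,10-tetramethylcycloundeca-2,4,10-triene-1,9-dione | O=C1/C=C(C)\C=C\C(C)(C)[C@H](O)CC(=O)/C(C)=C/1
F6 | step 9 | (1R,2S,4R,7R,8R)-4-hydroxy-3,3,7,11-tetramethyltricyclo[5.4.0.0^{2,8}]undec-10-ene-6,9-dione | O[C@@H]1CC(=O)[C@@]2(C)[C@@H]3C(=O)C=C(C)[C@H]2[C@@H]3C1(C)C
F7 | step 9 | (1R,2S,4R,7R,8R)-3,3,7,11-tetramethyl-6,9-dioxotricyclo[5.4.0.0^{2,8}]undec-10-en-4-yl 2-methylprop-2-enoate | C=C(C)C(=O)O[C@@H]1CC(=O)[C@@]2(C)[C@@H]3C(=O)C=C(C)[C@H]2[C@@H]3C1(C)C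
F8 | step 9 | (1R,2S,4R,6R,7R,8R)-6-hydroxy-3,3,7,11-tetramethyl-9-oxotricyclo[5.4.0.0^{2,8}]undec-10-en-4-yl 2-methylprop-2-enoate | C=C(C)C(=O)O[C@@H]1C[C@@H](O)[C@@]2(C)[C@@H]3C(=O)C=C(C)[C@H]2[C@@H]3C1(C)C
F9 | step 7 | (6R,7E,10Z)-11-iodo-3,3,7-trimethyl-4,9-dioxododeca-1,7,10-trien-6-yl (2Z)-2-methylbut-2-enoate | C=CC(C)(C)C(=O)C[C@@H](OC(=O)/C(C)=C\C)/C(C)=C/C(=O)/C=C(\I)C
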